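**Plan**

- Retrosynthesis first cuts the two C2–CH2 bonds of the methylene bridge, giving formaldehyde and two molecules of 7-acetyl-3,6,8-trihydroxy-4,4-dimethylnaphthalen-1(4H)-one.
- In the monomer, C4a–C8a and C7–C8 are cut together. Ring A carries acetyl at C7, oxygen at C6 and hydrogen at C5, which are C3, C4 and C5 of a 3-acetyl-4-methoxy-2-pyrone. C8–O and C8a are a siloxyalkyne tethered to pyrone C6 through C4 (CMe2), C3, C2 and C1 (ethylene ketal); the lactone leaves as CO2.
- The pyrone is cut at O1–C2, C3–acetyl and C5–C6 (acetoacetate dianion plus a Weinreb amide). The tether is cut at C2–C3 (aldol of a silyl ynone) and at C8–O (oxidation of the acetylide).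
- Forward: the chain C4a–C4–C3–C2–C1–C8a–C8 is built first, then the pyrone, then rings A and B in one thermal operation, then C3 carbinol to ketone, unmasking, and dimerisation through C2.
- Stereochemistry: the target is achiral. C3 is carried from the aldol to the oxidation as a racemic triethylsilyl-protected carbinol, because a β-keto ketal would not survive the ynolate and dianion steps.

Key step: step 11

Remark: compounds 6 to 23 are racemates at the C3 carbinol, so their SMILES carry no stereodescriptors; atom numbers C1–C8a refer to the naphthalenone skeleton of the target throughout.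

**Route**

Step 1
Reactants: 1 methyl 3-hydroxy-2,2-dimethylpropanoate
Product: 2 3-hydroxy-N-methoxy-N,2,2-trimethylpropanamide
Conditions: MeNHOMe·HCl, iPrMgCl, THF, −20 → 0 °C
Reagents that add atoms: N,O-dimethylhydroxylamine hydrochloride, CNOC.Cl
Why: Weinreb amidation of an ester with the magnesium amide of N,O-dimethylhydroxylamine is reliable for β-hydroxy esters and installs an acyl donor that has no α-hydrogen and survives the later strong-base steps.

Step 2
Reactants: 2 3-hydroxy-N-methoxy-N,2,2-trimethylpropanamide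
Product: 3 N-methoxy-N,2,2-trimethyl-3-oxopropanamide
Conditions: Dess–Martin periodinane, CH2Cl2, 0 → 23 °C
Reagents that add atoms: none
Why: Dess–Martin oxidation of a neopentylic primary alcohol should stop at the aldehyde, which cannot enolise.

Step 3
Reactants: 3 N-methoxy-N,2,2-trimethyl-3-oxopropanamide; 4 4-(trimethylsilyl)but-3-yn-2-one
Product: 6 rac-3-hydroxy-N-methoxy-N,2,2-trimethyl-5-oxo-7-(trimethylsilyl)hept-6-ynamide, via lithium enolate 5 (not isolated)
Conditions: 4, LiN(SiMe3)2, THF, −78 °C; then 3, −78 °C; H2O quench at −78 °C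
Reagents that add atoms: none
Why: Crossed aldol addition of the kinetic lithium enolate of a methyl ynone to a non-enolisable aldehyde forms C2–C3, and the new carbinol centre is racemic and is erased later by oxidation.

Step 4
Reactants: 6 rac-3-hydroxy-N-methoxy-N,2,2-trimethyl-5-oxo-7-(trimethylsilyl)hept-6-ynamide
Product: 7 rac-N-methoxy-N,2,2-trimethyl-5-oxo-3-(triethylsilyloxy)-7-(trimethylsilyl)hept-6-ynamide
Conditions: Et3SiOTf, 2,6-lutidine, CH2Cl2, −78 → 0 °C
Reagents that add atoms: triethylsilyl trifluoromethanesulfonate, CC[Si](CC)(CC)OS(=O)(=O)C(F)(F)F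
Why: Silylation with a silyl triflate and a hindered pyridine base should protect the aldol hydroxyl without retro-aldol cleavage or oxa-Michael closure onto the ynone.

Step 5
Reactants: 7 rac-N-methoxy-N,2,2-trimethyl-5-oxo-3-(triethylsilyloxy)-7-(trimethylsilyl)hept-6-ynamide
Product: 8 rac-N-methoxy-N,2,2-trimethyl-3-(triethylsilyloxy)-4-{2-[(trimethylsilyl)ethynyl]-1,3-dioxolan-2-yl}butanamide
Conditions: Me3SiOCH2CH2OSiMe3, Me3SiOTf (cat.), CH2Cl2, −78 → −20 °C; pyridine quench
Reagents that add atoms: 1,2-bis(trimethylsilyloxy)ethane, C[Si](C)(C)OCCO[Si](C)(C)C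
Why: Noyori ketalisation converts ynones into dioxolanes at low temperature and removes the acceptor carbonyl, so that the alkyne can later be made electron-rich.

Step 6
Reactants: 8 rac-N-methoxy-N,2,2-trimethyl-3-(triethylsilyloxy)-4-{2-[(trimethylsilyl)ethynyl]-1,3-dioxolan-2-yl}butanamide
Product: 9 rac-4-(2-ethynyl-1,3-dioxolan-2-yl)-N-methoxy-N,2,2-trimethyl-3-(triethylsilyloxy)butanamide
Conditions: K2CO3 (cat.), MeOH, 0 °C
Reagents that add atoms: none
Why: Carbonate-catalysed methanolysis cleaves the alkynyl C–Si bond selectively in the presence of the hindered triethylsilyl ether.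

Step 7
Reactants: 9 rac-4-(2-ethynyl-1,3-dioxolan-2-yl)-N-methoxy-N,2,2-trimethyl-3-(triethylsilyloxy)butanamide
Product: 12 rac-N-methoxy-N,2,2-trimethyl-3-(triethylsilyloxy)-4-[2-(triisopropylsilyloxyethynyl)-1,3-dioxolan-2-yl]butanamide, via lithium acetylide 10 (not isolated), via lithium ynolate 11 (not isolated)
Conditions: LiN(SiMe3)2, THF, −78 °C; tBuOOLi (from tBuOOH and LiN(SiMe3)2), −78 → 0 °C; iPr3SiOTf, −78 → 0 °C
Reagents that add atoms: tert-butyl hydroperoxide, CC(C)(C)OO; triisopropylsilyl trifluoromethanesulfonate, CC(C)[Si](OS(=O)(=O)C(F)(F)F)(C(C)C)C(C)C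
Why: Julia oxidation of a lithium acetylide with lithium tert-butyl peroxide gives the ynolate, whose O-silylation with a bulky silyl triflate gives the siloxyalkyne, and ketal, silyl ether and the non-enolisable Weinreb amide tolerate the amide base.

Step 8
Reactants: 12 rac-N-methoxy-N,2,2-trimethyl-3-(triethylsilyloxy)-4-[2-(triisopropylsilyloxyethynyl)-1,3-dioxolan-2-yl]butanamide; 13 methyl acetoacetate
Product: 15 rac-methyl 6,6-dimethyl-3,5-dioxo-7-(triethylsilyloxy)-8-[2-(triisopropylsilyloxyethynyl)-1,3-dioxolan-2-yl]octanoate, via acetoacetate dianion 14 (not isolated)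
Conditions: 13, LiN(iPr)2 (2 equiv per 13), THF, 0 °C; then 12, 0 → 23 °C; pH 7 buffer
Reagents that add atoms: none
Why: Claisen-type acylation of the γ-carbon of a β-keto ester dianion by a Weinreb amide stops at the ketone stage through the chelated tetrahedral adduct and gives the 3,5-dioxo ester.

Step 9
Reactants: 15 rac-methyl 6,6-dimethyl-3,5-dioxo-7-(triethylsilyloxy)-8-[2-(triisopropylsilyloxyethynyl)-1,3-dioxolan-2-yl]octanoate; 16 acetic anhydride
Product: 19 rac-3-acetyl-4-hydroxy-6-{2-methyl-3-(triethylsilyloxy)-4-[2-(triisopropylsilyloxyethynyl)-1,3-dioxolan-2-yl]butan-2-yl}-2H-pyran-2-one, via 4-hydroxypyrone 17 (not isolated), via 4-acetoxypyrone 18 (not isolated)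
Conditions: DBU, PhMe, 23 °C; then 16, DMAP, 60 °C; pH 6 buffer
Reagents that add atoms: none
Why: DBU-mediated enol-lactonisation of a 3,5-dioxo ester gives the 4-hydroxy-2-pyrone, and O-acetylation followed by DMAP-catalysed O-to-C acyl migration (Fries-type rearrangement of the enol ester) places the acetyl group at pyrone C3 in a medium that stays basic and so spares the ynol ether.

Step 10
Reactants: 19 rac-3-acetyl-4-hydroxy-6-{2-methyl-3-(triethylsilyloxy)-4-[2-(triisopropylsilyloxyethynyl)-1,3-dioxolan-2-yl]butan-2-yl}-2H-pyran-2-one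
Product: 20 rac-3-acetyl-4-methoxy-6-{2-methyl-3-(triethylsilyloxy)-4-[2-(triisopropylsilyloxyethynyl)-1,3-dioxolan-2-yl]butan-2-yl}-2H-pyran-2-one
Conditions: Me2SO4, K2CO3, acetone, 23 °C
Reagents that add atoms: dimethyl sulfate, COS(=O)(=O)OC
Why: O-Alkylation of the potassium salt of the chelated enol with dimethyl sulfate should give the 4-methoxy-2-pyrone, as is known for dehydroacetic acid.

Step 11
Reactants: 20 rac-3-acetyl-4-methoxy-6-{2-methyl-3-(triethylsilyloxy)-4-[2-(triisopropylsilyloxyethynyl)-1,3-dioxolan-2-yl]butan-2-yl}-2H-pyran-2-one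
Product: 22 rac-C1 ethylene ketal of 7-acetyl-6-methoxy-4,4-dimethyl-3-(triethylsilyloxy)-8-(triisopropylsilyloxy)-3,4-dihydronaphthalen-1(2H)-one, via bridged lactone 21 (not isolated)
Conditions: o-xylene, 2,6-di-tert-butyl-4-methylpyridine (cat.), 140 °C, sealed tube
Reagents that add atoms: none
Why: The 3-acetyl-2-pyrone is an electron-poor diene and the siloxyalkyne an electron-rich dienophile, so an intramolecular Diels–Alder reaction of inverse electron demand should join the nucleophilic alkyne carbon (future C8a) to pyrone C6 (future C4a) and the oxygen-bearing carbon (future C8) to pyrone C3 (future C7), giving bridged lactone 21. Retro-Diels–Alder loss of CO2 from 21 then aromatises ring A with acetyl, methoxy, hydrogen and siloxy groups already in their final positions. The closest known reaction type is the thermal cycloaddition of 2-pyrones to tethered alkynes with extrusion of CO2. Ring B is closed as a six-membered carbocycle by the intramolecular (4+2) bond C4a–C8a through the four-atom tether, and ring A is closed in the same (4+2) event by bond C7–C8 and made permanent by the cycloreversion. No stereocentre is created in the product, since the bridgehead centres of 21 vanish with CO2 and the racemic C3 carbinol is a spectator. The step needs regiocontrol and a cycloaddition faster than silyl migration or protonation of the ynol ether; the tether fixes the former, and polarity matching, the geminal methyl groups and acid-free conditions should secure the latter.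

Step 12
Reactants: 22 rac-C1 ethylene ketal of 7-acetyl-6-methoxy-4,4-dimethyl-3-(triethylsilyloxy)-8-(triisopropylsilyloxy)-3,4-dihydronaphthalen-1(2H)-one
Product: 23 rac-C1 ethylene ketal of 7-acetyl-3,8-dihydroxy-6-methoxy-4,4-dimethyl-3,4-dihydronaphthalen-1(2H)-one
Conditions: Bu4NF, THF, 0 → 23 °C
Reagents that add atoms: none
Why: Fluoride cleaves both the aryl triisopropylsilyl ether and the triethylsilyl ether and leaves ketal, methyl ether and acetyl group untouched.

Step 13
Reactants: 23 rac-C1 ethylene ketal of 7-acetyl-3,8-dihydroxy-6-methoxy-4,4-dimethyl-3,4-dihydronaphthalen-1(2H)-one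
Product: 24 C1 ethylene ketal of 7-acetyl-8-hydroxy-6-methoxy-4,4-dimethylnaphthalene-1,3(2H,4H)-dione
Conditions: Dess–Martin periodinane, pyridine, CH2Cl2, 0 → 23 °C
Reagents that add atoms: none
Why: Dess–Martin oxidation of the secondary carbinol gives the C3 ketone and erases the only stereocentre, while the phenol is hydrogen-bonded to the acetyl group and should not be oxidised.

Step 14
Reactants: 24 C1 ethylene ketal of 7-acetyl-8-hydroxy-6-methoxy-4,4-dimethylnaphthalene-1,3(2H,4H)-dione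
Product: 25 7-acetyl-3,8-dihydroxy-6-methoxy-4,4-dimethylnaphthalen-1(4H)-one
Conditions: 2 M aq. HCl, THF, 45 °C
Reagents that add atoms: water, O
Why: Acid-catalysed ketal hydrolysis releases the C1 ketone and is driven by formation of the chelated, enolised β-diketone.

Step 15
Reactants: 25 7-acetyl-3,8-dihydroxy-6-methoxy-4,4-dimethylnaphthalen-1(4H)-one
Product: 26 7-acetyl-3,6,8-trihydroxy-4,4-dimethylnaphthalen-1(4H)-one
Conditions: BCl3, CH2Cl2, −78 → 0 °C; aq. work-up
Reagents that add atoms: none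
Why: BCl3 cleaves aryl methyl ethers ortho to a carbonyl group through a six-membered boron chelate and leaves the dione intact.

Step 16
Reactants: 26 7-acetyl-3,6,8-trihydroxy-4,4-dimethylnaphthalen-1(4H)-one (two molecules); 27 formaldehyde
Product: 30 2,2'-methylenebis[7-acetyl-3,6,8-trihydroxy-4,4-dimethylnaphthalen-1(4H)-one] (CNP0295164.0), via hydroxymethyl adduct 28 (not isolated), via methylidene trione 29 (not isolated)
Conditions: 37% aq. CH2O (0.5 equiv), EtOH, 23 °C
Reagents that add atoms: none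
Why: Knoevenagel condensation of the cyclic 1,3-dione with formaldehyde followed by Michael addition of a second dione (the dimedone–formaldehyde reaction) joins two monomers through C2, the enolised dione being far more nucleophilic than the hindered aromatic C5.

**Compound list**

1 | methyl 3-hydroxy-2,2-dimethylpropanoate | COC(=O)C(C)(C)CO | starting material
2 | 3-hydroxy-N-methoxy-N,2,2-trimethylpropanamide | CON(C)C(=O)C(C)(C)CO | intermediate
3 | N-methoxy-N,2,2-trimethyl-3-oxopropanamide | CON(C)C(=O)C(C)(C)C=O | intermediate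
4 | 4-(trimethylsilyl)but-3-yn-2-one | CC(=O)C#C[Si](C)(C)C | starting material
5 | lithium 4-(trimethylsilyl)but-1-en-3-yn-2-olate (lithium enolate of 4) | [Li+].C=C([O-])C#C[Si](C)(C)C | intermediate
6 | rac-3-hydroxy-N-methoxy-N,2,2-trimethyl-5-oxo-7-(trimethylsilyl)hept-6-ynamide | CON(C)C(=O)C(C)(C)C(O)CC(=O)C#C[Si](C)(C)C | intermediate
7 | rac-N-methoxy-N,2,2-trimethyl-5-oxo-3-(triethylsilyloxy)-7-(trimethylsilyl)hept-6-ynamide | CON(C)C(=O)C(C)(C)C(O[Si](CC)(CC)CC)CC(=O)C#C[Si](C)(C)C | intermediate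
8 | rac-N-methoxy-N,2,2-trimethyl-3-(triethylsilyloxy)-4-{2-[(trimethylsilyl)ethynyl]-1,3-dioxolan-2-yl}butanamide | CON(C)C(=O)C(C)(C)C(O[Si](CC)(CC)CC)CC1(OCCO1)C#C[Si](C)(C)C | intermediate
9 | rac-4-(2-ethynyl-1,3-dioxolan-2-yl)-N-methoxy-N,2,2-trimethyl-3-(triethylsilyloxy)butanamide | CON(C)C(=O)C(C)(C)C(O[Si](CC)(CC)CC)CC1(OCCO1)C#C | intermediate
10 | lithium acetylide of 9 | [Li+].CON(C)C(=O)C(C)(C)C(O[Si](CC)(CC)CC)CC1(OCCO1)C#[C-] | intermediate
11 | lithium ynolate derived from 10 | [Li+].CON(C)C(=O)C(C)(C)C(O[Si](CC)(CC)CC)CC1(OCCO1)C#C[O-] | intermediate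
12 | rac-N-methoxy-N,2,2-trimethyl-3-(triethylsilyloxy)-4-[2-(triisopropylsilyloxyethynyl)-1,3-dioxolan-2-yl]butanamide | CON(C)C(=O)C(C)(C)C(O[Si](CC)(CC)CC)CC1(OCCO1)C#CO[Si](C(C)C)(C(C)C)C(C)C | intermediate
13 | methyl acetoacetate | COC(=O)CC(C)=O | starting material
14 | dilithium dianion of methyl acetoacetate | [Li+].[Li+].COC([O-])=CC([O-])=C | intermediate
15 | rac-methyl 6,6-dimethyl-3,5-dioxo-7-(triethylsilyloxy)-8-[2-(triisopropylsilyloxyethynyl)-1,3-dioxolan-2-yl]octanoate | COC(=O)CC(=O)CC(=O)C(C)(C)C(O[Si](CC)(CC)CC)CC1(OCCO1)C#CO[Si](C(C)C)(C(C)C)C(C)C | intermediate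
16 | acetic anhydride | CC(=O)OC(C)=O | starting material
17 | rac-4-hydroxy-6-{2-methyl-3-(triethylsilyloxy)-4-[2-(triisopropylsilyloxyethynyl)-1,3-dioxolan-2-yl]butan-2-yl}-2H-pyran-2-one | OC1=CC(=O)OC(=C1)C(C)(C)C(O[Si](CC)(CC)CC)CC1(OCCO1)C#CO[Si](C(C)C)(C(C)C)C(C)C | intermediate
18 | rac-2-oxo-6-{2-methyl-3-(triethylsilyloxy)-4-[2-(triisopropylsilyloxyethynyl)-1,3-dioxolan-2-yl]butan-2-yl}-2H-pyran-4-yl acetate | CC(=O)OC1=CC(=O)OC(=C1)C(C)(C)C(O[Si](CC)(CC)CC)CC1(OCCO1)C#CO[Si](C(C)C)(C(C)C)C(C)C | intermediate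
19 | rac-3-acetyl-4-hydroxy-6-{2-methyl-3-(triethylsilyloxy)-4-[2-(triisopropylsilyloxyethynyl)-1,3-dioxolan-2-yl]butan-2-yl}-2H-pyran-2-one | CC(=O)C1=C(O)C=C(OC1=O)C(C)(C)C(O[Si](CC)(CC)CC)CC1(OCCO1)C#CO[Si](C(C)C)(C(C)C)C(C)C | intermediate
20 | rac-3-acetyl-4-methoxy-6-{2-methyl-3-(triethylsilyloxy)-4-[2-(triisopropylsilyloxyethynyl)-1,3-dioxolan-2-yl]butan-2-yl}-2H-pyran-2-one | CC(=O)C1=C(OC)C=C(OC1=O)C(C)(C)C(O[Si](CC)(CC)CC)CC1(OCCO1)C#CO[Si](C(C)C)(C(C)C)C(C)C | intermediate
21 | bridged bicyclic lactone (2-oxabicyclo[2.2.2]octadienone cycloadduct of 20, mixture of diastereomers) | CC(=O)C12C(OC)=CC3(OC1=O)C(C)(C)C(O[Si](CC)(CC)CC)CC4(OCCO4)C3=C2O[Si](C(C)C)(C(C)C)C(C)C | intermediate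
22 | rac-C1 ethylene ketal of 7-acetyl-6-methoxy-4,4-dimethyl-3-(triethylsilyloxy)-8-(triisopropylsilyloxy)-3,4-dihydronaphthalen-1(2H)-one | CC(=O)c1c(OC)cc2c(c1O[Si](C(C)C)(C(C)C)C(C)C)C1(OCCO1)CC(O[Si](CC)(CC)CC)C2(C)C | intermediate
23 | rac-C1 ethylene ketal of 7-acetyl-3,8-dihydroxy-6-methoxy-4,4-dimethyl-3,4-dihydronaphthalen-1(2H)-one | CC(=O)c1c(OC)cc2c(c1O)C1(OCCO1)CC(O)C2(C)C | intermediate
24 | C1 ethylene ketal of 7-acetyl-8-hydroxy-6-methoxy-4,4-dimethylnaphthalene-1,3(2H,4H)-dione | CC(=O)c1c(OC)cc2c(c1O)C1(OCCO1)CC(=O)C2(C)C | intermediate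
25 | 7-acetyl-3,8-dihydroxy-6-methoxy-4,4-dimethylnaphthalen-1(4H)-one | CC(=O)c1c(OC)cc2c(c1O)C(=O)C=C(O)C2(C)C | intermediate
26 | 7-acetyl-3,6,8-trihydroxy-4,4-dimethylnaphthalen-1(4H)-one | CC(=O)c1c(O)cc2c(c1O)C(=O)C=C(O)C2(C)C | intermediate
27 | formaldehyde | C=O | starting material
28 | 7-acetyl-3,6,8-trihydroxy-2-(hydroxymethyl)-4,4-dimethylnaphthalen-1(4H)-one | CC(=O)c1c(O)cc2c(c1O)C(=O)C(CO)=C(O)C2(C)C | intermediate
29 | 7-acetyl-6,8-dihydroxy-4,4-dimethyl-2-methylidenenaphthalene-1,3(2H,4H)-dione | CC(=O)c1c(O)cc2c(c1O)C(=O)C(=C)C(=O)C2(C)C | intermediate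
30 | 2,2'-methylenebis[7-acetyl-3,6,8-trihydroxy-4,4-dimethylnaphthalen-1(4H)-one] (CNP0295164.0) | CC(=O)c1c(O)cc2c(c1O)C(=O)C(CC1=C(O)C(C)(C)c3cc(O)c(C(C)=O)c(O)c3C1=O)=C(O)C2(C)C | target

**Step count and risks**

Total step count: 16. Longest linear sequence: 16 steps, from methyl 3-hydroxy-2,2-dimethylpropanoate 1.

Steps most likely to fail:

Step 11. The silyl group of the ynol ether may migrate from oxygen to carbon, or the ynol ether may be protonated, faster than the methoxy-donated pyrone adds the alkyne. The fallback replaces the donor on the diene by an acceptor. It sets out from 19: tosylation (TsCl, Et3N, CH2Cl2) should give rac-3-acetyl-2-oxo-6-{2-methyl-3-(triethylsilyloxy)-4-[2-(triisopropylsilyloxyethynyl)-1,3-dioxolan-2-yl]butan-2-yl}-2H-pyran-4-yl 4-methylbenzenesulfonate F1. Its much more electron-poor diene should undergo the same cycloaddition at lower temperature (toluene, 80–110 °C) through the bridged lactone F2 and lose CO2 to give the aryl tosylate F3, the C1 ethylene ketal of 7-acetyl-4,4-dimethyl-6-tosyloxy-3-(triethylsilyloxy)-8-(triisopropylsilyloxy)-3,4-dihydronaphthalen-1(2H)-one. Bu4NF should then give the diol tosylate F4, Dess–Martin oxidation the keto ketal tosylate F5, and aqueous HCl the dione tosylate F6 (7-acetyl-3,8-dihydroxy-4,4-dimethyl-1-oxo-1,4-dihydronaphthalen-6-yl 4-methylbenzenesulfonate). KOH in aqueous methanol should cleave the sulfonate and return the route at 26, without the BCl3 step.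

Step 8. Attack of the dianion on the amide carbonyl, which is flanked by a quaternary carbon and a silyloxy-bearing carbon, may be too slow, so that the dianion acts only as a base or degrades the N-methoxy amide. The fallback goes through the aldehyde oxidation level and sets out from 12: reduction with iBu2AlH (THF, −78 °C) should give the aldehyde F7, rac-2,2-dimethyl-3-(triethylsilyloxy)-4-[2-(triisopropylsilyloxyethynyl)-1,3-dioxolan-2-yl]butanal. Addition of dianion 14 at −78 °C should give the δ-hydroxy-β-keto ester F8, methyl 5-hydroxy-6,6-dimethyl-3-oxo-7-(triethylsilyloxy)-8-[2-(triisopropylsilyloxyethynyl)-1,3-dioxolan-2-yl]octanoate. Dess–Martin oxidation with pyridine should return the route at 15.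

Step 10. The ambident anion of the 3-acetyl-4-hydroxypyrone may be methylated at the lactone oxygen (giving a 2-methoxy-4-pyranone), at the acetyl oxygen or at C3. The fallback sets out from 19 and replaces enolate alkylation by a Mitsunobu reaction (MeOH, PPh3, diisopropyl azodicarboxylate, THF, 0 °C), in which the neutral acidic enol is alkylated by the alkoxyphosphonium ion at O4; it returns directly at 20 and makes no new compound.

Further compounds
F1 | step 11 | rac-3-acetyl-2-oxo-6-{2-methyl-3-(triethylsilyloxy)-4-[2-(triisopropylsilyloxyethynyl)-1,3-dioxolan-2-yl]butan-2-yl}-2H-pyran-4-yl 4-methylbenzenesulfonate | CC(=O)C1=C(OS(=O)(=O)c2ccc(C)cc2)C=C(OC1=O)C(C)(C)C(O[Si](CC)(CC)CC)CC1(OCCO1)C#CO[Si](C(C)C)(C(C)C)C(C)C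
F2 | step 11 | bridged bicyclic lactone cycloadduct of F1 (not isolated) | CC(=O)C12C(OS(=O)(=O)c5ccc(C)cc5)=CC3(OC1=O)C(C)(C)C(O[Si](CC)(CC)CC)CC4(OCCO4)C3=C2O[Si](C(C)C)(C(C)C)C(C)C
F3 | step 11 | rac-C1 ethylene ketal of 7-acetyl-4,4-dimethyl-6-tosyloxy-3-(triethylsilyloxy)-8-(triisopropylsilyloxy)-3,4-dihydronaphthalen-1(2H)-one | CC(=O)c1c(OS(=O)(=O)c3ccc(C)cc3)cc2c(c1O[Si](C(C)C)(C(C)C)C(C)C)C1(OCCO1)CC(O[Si](CC)(CC)CC)C2(C)C
F4 | step 11 | rac-C1 ethylene ketal of 7-acetyl-3,8-dihydroxy-4,4-dimethyl-6-tosyloxy-3,4-dihydronaphthalen-1(2H)-one | CC(=O)c1c(OS(=O)(=O)c3ccc(C)cc3)cc2c(c1O)C1(OCCO1)CC(O)C2(C)C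
F5 | step 11 | C1 ethylene ketal of 7-acetyl-8-hydroxy-4,4-dimethyl-6-tosyloxynaphthalene-1,3(2H,4H)-dione | CC(=O)c1c(OS(=O)(=O)c3ccc(C)cc3)cc2c(c1O)C1(OCCO1)CC(=O)C2(C)C
F6 | step 11 | 7-acetyl-3,8-dihydroxy-4,4-dimethyl-1-oxo-1,4-dihydronaphthalen-6-yl 4-methylbenzenesulfonate | CC(=O)c1c(OS(=O)(=O)c3ccc(C)cc3)cc2c(c1O)C(=O)C=C(O)C2(C)C
F7 | step 8 | rac-2,2-dimethyl-3-(triethylsilyloxy)-4-[2-(triisopropylsilyloxyethynyl)-1,3-dioxolan-2-yl]butanal | O=CC(C)(C)C(O[Si](CC)(CC)CC)CC1(OCCO1)C#CO[Si](C(C)C)(C(C)C)C(C)C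
F8 | step 8 | methyl 5-hydroxy-6,6-dimethyl-3-oxo-7-(triethylsilyloxy)-8-[2-(triisopropylsilyloxyethynyl)-1,3-dioxolan-2-yl]octanoate (mixture of diastereomers) | COC(=O)CC(=O)CC(O)C(C)(C)C(O[Si](CC)(CC)CC)CC1(OCCO1)C#CO[Si](C(C)C)(C(C)C)C(C)C
F0 | step 10 | none | none
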